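**Strategy.** The γ-lactone of the cis-fused 1,2-dioxane–γ-lactone core is cut at its acyl bond C7–C6 and its alkyl bond O5–C4a (furo[3,2-c][1,2]dioxine numbering). C7, C7a and C4a then map onto the terminal alkyne carbon, the internal alkyne carbon and the carbinol carbon of a tertiary propargylic ester. In one flask, palladium-catalysed hydroxycarbonylation makes C7–C6 through an allenylpalladium, and silver-catalysed cycloisomerisation of the resulting allenoic acid makes O5–C4a with centre-to-axis-to-centre chirality transfer. The precursor is a propargylic trifluoroacetate bearing a Sharpless-derived epoxide; the epoxide first steers C4a and later delivers the C3 hydroperoxide, whose conjugate addition to the butenolide closes the dioxane.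

Key step: step 14

Remark on the chemistry (locants): the bicyclic core is numbered O1, O2 (peroxide), C3 (quaternary, side chain), C4 (CH2), C4a (quaternary, methyl), O5 (lactone oxygen), C6 (carbonyl), C7 (CH2), C7a (CH).
Remark on the chemistry (assumption): MeMgBr is assumed to add to the carbonyl group of the terminal ynone 16 at −78 °C faster than it deprotonates the alkyne C–H.

Step 1
Reactants: 1 pent-4-en-1-ol; 2 styrene
Product: 3 (4E)-5-phenylpent-4-en-1-ol
Conditions: RuCl2(=CHPh)(PCy3)(H2IMes) (second-generation Grubbs catalyst, 2 mol %), styrene (3 equiv), CH2Cl2, 40 °C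
Reagents that add atoms: none
Why: Olefin cross-metathesis of a terminal alkenol with excess styrene should give the thermodynamically favoured (E)-styrene with loss of ethene.

Step 2
Reactants: 3 (4E)-5-phenylpent-4-en-1-ol; 4 1-phenyl-1H-tetrazole-5-thiol
Product: 5 1-phenyl-5-{[(4E)-5-phenylpent-4-en-1-yl]sulfanyl}-1H-tetrazole
Conditions: PPh3, DIAD, THF, 0 °C → rt
Reagents that add atoms: none
Why: Mitsunobu thioetherification of a primary alcohol with the acidic tetrazolethiol should proceed by SN2 at carbon.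

Step 3
Reactants: 5 1-phenyl-5-{[(4E)-5-phenylpent-4-en-1-yl]sulfanyl}-1H-tetrazole
Product: 6 1-phenyl-5-{[(4E)-5-phenylpent-4-en-1-yl]sulfonyl}-1H-tetrazole
Conditions: (NH4)6Mo7O24·4H2O (cat.), 30% H2O2, EtOH, 0 °C → rt
Reagents that add atoms: hydrogen peroxide, OO
Why: Molybdate-catalysed sulfide oxidation with hydrogen peroxide should reach the sulfone without touching the styrene double bond.

Step 4
Reactants: 7 (R)-citronellal
Product: 8 (4R)-4,8-dimethylnon-7-en-1-yne
Conditions: dimethyl (1-diazo-2-oxopropyl)phosphonate, K2CO3, MeOH, rt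
Reagents that add atoms: dimethyl (1-diazo-2-oxopropyl)phosphonate, COP(=O)(OC)C(=[N+]=[N-])C(C)=O
Why: Ohira–Bestmann (Seyferth–Gilbert) homologation turns the aldehyde into the terminal alkyne under mild base, and the stereocentre, being β to the carbonyl group, is not at risk.

Step 5
Reactants: 8 (4R)-4,8-dimethylnon-7-en-1-yne
Product: 9 (4R)-4-methylhept-6-ynal
Conditions: O3, CH2Cl2/MeOH, Sudan Red 7B (indicator), −78 °C; then Me2S
Reagents that add atoms: ozone, [O-][O+]=O
Why: Ozonolysis with reductive work-up should cleave the electron-rich trisubstituted alkene far faster than the terminal alkyne, the dye marking the end point.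

Step 6
Reactants: 9 (4R)-4-methylhept-6-ynal; 6 1-phenyl-5-{[(4E)-5-phenylpent-4-en-1-yl]sulfonyl}-1H-tetrazole
Product: 10 (4R,7E,11E)-4-methyl-12-phenyldodeca-7,11-dien-1-yne
Conditions: KN(SiMe3)2, DME, −60 °C → rt
Reagents that add atoms: none
Why: Julia–Kocienski olefination of an unbranched aldehyde with a primary 1-phenyltetrazolyl sulfone should favour the (E)-alkene, and the sulfonyl carbanion is too weak a base to deprotonate the alkyne.

Step 7
Reactants: 10 (4R,7E,11E)-4-methyl-12-phenyldodeca-7,11-dien-1-yne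
Product: 12 (2E,5R,8E,12E)-3,5-dimethyl-13-phenyltrideca-2,8,12-trien-1-ol, via alkenyldimethylalane 11 (not isolated)
Conditions: Me3Al, Cp2ZrCl2 (cat.), CH2Cl2, 0 °C → rt; then n-BuLi, (CH2O)n, THF, −78 °C → rt
Reagents that add atoms: trimethylaluminium, C[Al](C)C; paraformaldehyde (as formaldehyde), C=O
Why: Negishi zirconium-catalysed carboalumination adds methyl and aluminium syn across the terminal alkyne with methyl on the internal carbon, and the derived alanate is hydroxymethylated with retention, which fixes the (E)-trisubstituted alkene.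

Step 8
Reactants: 12 (2E,5R,8E,12E)-3,5-dimethyl-13-phenyltrideca-2,8,12-trien-1-ol
Product: 13 [(2S,3S)-3-methyl-3-[(2R,5E,9E)-2-methyl-10-phenyldeca-5,9-dien-1-yl]oxiran-2-yl]methanol
Conditions: Ti(OiPr)4 (cat.), L-(+)-diethyl tartrate, t-BuOOH, 4 Å MS, CH2Cl2, −20 °C
Reagents that add atoms: tert-butyl hydroperoxide, CC(C)(C)OO
Why: Sharpless asymmetric epoxidation with the L-(+)-tartrate should deliver oxygen to one face of the (E)-allylic alcohol only, setting the two epoxide carbons (the future C4 and C3) as 2S,3S and leaving the isolated alkenes untouched.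

Step 9
Reactants: 13 [(2S,3S)-3-methyl-3-[(2R,5E,9E)-2-methyl-10-phenyldeca-5,9-dien-1-yl]oxiran-2-yl]methanol
Product: 14 (2R,3S)-3-methyl-3-[(2R,5E,9E)-2-methyl-10-phenyldeca-5,9-dien-1-yl]oxirane-2-carbaldehyde
Conditions: Dess–Martin periodinane, NaHCO3, CH2Cl2, 0 °C → rt
Reagents that add atoms: none
Why: Buffered Dess–Martin oxidation should give the epoxy aldehyde without epimerising the α-epoxy centre.

Step 10
Reactants: 14 (2R,3S)-3-methyl-3-[(2R,5E,9E)-2-methyl-10-phenyldeca-5,9-dien-1-yl]oxirane-2-carbaldehyde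
Product: 15 (1RS)-1-[(2S,3S)-3-methyl-3-[(2R,5E,9E)-2-methyl-10-phenyldeca-5,9-dien-1-yl]oxiran-2-yl]prop-2-yn-1-ol
Conditions: HC≡CMgBr, THF, −78 °C
Reagents that add atoms: ethynylmagnesium bromide, C#C[Mg]Br
Why: Grignard 1,2-addition of the acetylide to the aldehyde; the configuration of the new carbinol is of no consequence because step 11 removes it.

Step 11
Reactants: 15 (1RS)-1-[(2S,3S)-3-methyl-3-[(2R,5E,9E)-2-methyl-10-phenyldeca-5,9-dien-1-yl]oxiran-2-yl]prop-2-yn-1-ol
Product: 16 1-[(2R,3S)-3-methyl-3-[(2R,5E,9E)-2-methyl-10-phenyldeca-5,9-dien-1-yl]oxiran-2-yl]prop-2-yn-1-one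
Conditions: Dess–Martin periodinane, NaHCO3, CH2Cl2, 0 °C
Reagents that add atoms: none
Why: Dess–Martin oxidation of the secondary propargylic alcohol should give the α,β-epoxy ynone under neutral conditions.

Step 12
Reactants: 16 1-[(2R,3S)-3-methyl-3-[(2R,5E,9E)-2-methyl-10-phenyldeca-5,9-dien-1-yl]oxiran-2-yl]prop-2-yn-1-one
Product: 17 (2S)-2-[(2S,3S)-3-methyl-3-[(2R,5E,9E)-2-methyl-10-phenyldeca-5,9-dien-1-yl]oxiran-2-yl]but-3-yn-2-ol
Conditions: MeMgBr, Et2O/CH2Cl2, −78 °C
Reagents that add atoms: methylmagnesium bromide, C[Mg]Br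
Why: Cram-chelate-controlled Grignard addition: magnesium bridges the carbonyl and epoxide oxygens and methyl should enter from the face of the α-hydrogen, anti to the epoxide C–C bond, which sets the tertiary carbinol (the future C4a) as 2S.

Step 13
Reactants: 17 (2S)-2-[(2S,3S)-3-methyl-3-[(2R,5E,9E)-2-methyl-10-phenyldeca-5,9-dien-1-yl]oxiran-2-yl]but-3-yn-2-ol
Product: 18 (2S)-2-[(2R,3S)-3-methyl-3-[(2R,5E,9E)-2-methyl-10-phenyldeca-5,9-dien-1-yl]oxiran-2-yl]but-3-yn-2-yl trifluoroacetate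
Conditions: (CF3CO)2O, pyridine, DMAP (cat.), CH2Cl2, −20 °C
Reagents that add atoms: trifluoroacetic anhydride, O=C(OC(=O)C(F)(F)F)C(F)(F)F
Why: Acylation of the tertiary propargylic alcohol gives an isolable ester that ionises readily toward palladium, where a tertiary sulfonate would not survive.

Step 14
Reactants: 18 (2S)-2-[(2R,3S)-3-methyl-3-[(2R,5E,9E)-2-methyl-10-phenyldeca-5,9-dien-1-yl]oxiran-2-yl]but-3-yn-2-yl trifluoroacetate
Product: 20 (5R)-5-methyl-5-[(2R,3S)-3-methyl-3-[(2R,5E,9E)-2-methyl-10-phenyldeca-5,9-dien-1-yl]oxiran-2-yl]furan-2(5H)-one, via allenoic acid 19 (not isolated)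
Conditions: Pd(PPh3)4 (5 mol %), CO (1 atm), 2,6-lutidine, THF/H2O, 0 °C → rt; then AgNO3 (0.5 equiv), acetone, rt, same flask
Reagents that add atoms: carbon monoxide, [C-]#[O+]; water, O
Why: Zerovalent palladium should ionise the propargylic trifluoroacetate by anti SN2′ attack at the terminal alkyne carbon to give a σ-allenylpalladium of defined axial chirality, CO then inserts into the carbon–palladium bond (forming C7–C6) and water releases allenoic acid 19; monovalent silver activates the allene and the carboxyl oxygen adds to the former carbinol carbon (forming O5–C4a), followed by protodemetalation. The closest known reaction type is the palladium-catalysed hydroxycarbonylation of propargylic esters to 2,3-dienoic acids joined to the silver nitrate-catalysed cycloisomerisation of allenoic acids to butenolides. The butenolide ring closes in a 5-endo-trig mode at the allene terminus. The quaternary stereocentre C4a is controlled by centre-to-axis-to-centre chirality transfer: the anti ionisation fixes the allene axis (Sa) and the carboxyl group can reach the allene terminus only from its own side, so the new C–O bond forms on the face opposite to the departed trifluoroacetate (net inversion, hence the 2S carbinol of 17). The step needs SN2′ ionisation to the allenyl rather than the propargyl or an allyl-type complex and retention of the axial configuration until CO insertion; the unhindered terminal alkyne carbon, the fully substituted carbinol carbon and the absence of an alkene next to it in 18 secure the first, low temperature and a CO atmosphere the second.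

Step 15
Reactants: 20 (5R)-5-methyl-5-[(2R,3S)-3-methyl-3-[(2R,5E,9E)-2-methyl-10-phenyldeca-5,9-dien-1-yl]oxiran-2-yl]furan-2(5H)-one
Product: 21 (5R)-5-[(1S,2R,4R,7E,11E)-2-hydroperoxy-1-hydroxy-2,4-dimethyl-12-phenyldodeca-7,11-dien-1-yl]-5-methylfuran-2(5H)-one
Conditions: H2O2 (anhydrous, in Et2O), H3PMo12O40 (cat.), Et2O, rt
Reagents that add atoms: hydrogen peroxide, OO
Why: Acid-catalysed perhydrolysis of a trisubstituted epoxide: hydrogen peroxide should attack the tertiary carbon, which carries positive charge best and lies remote from the electron-withdrawing lactone oxygen, from the back, so the future C3 is set with inversion.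

Step 16
Reactants: 21 (5R)-5-[(1S,2R,4R,7E,11E)-2-hydroperoxy-1-hydroxy-2,4-dimethyl-12-phenyldodeca-7,11-dien-1-yl]-5-methylfuran-2(5H)-one
Product: 22 (3R,4S,4aS,7aS)-4-hydroxy-3,4a-dimethyl-3-[(2R,5E,9E)-2-methyl-10-phenyldeca-5,9-dien-1-yl]tetrahydro-3H-furo[3,2-c][1,2]dioxin-6(4H)-one
Conditions: Et2NH (cat.), CF3CH2OH, rt
Reagents that add atoms: none
Why: Intramolecular oxa-Michael addition (6-exo-trig) of the hydroperoxide to the butenolide; the tether can reach the β-carbon only from the face on which it is attached, so C7a is set by C4a as the cis ring fusion.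

Step 17
Reactants: 22 (3R,4S,4aS,7aS)-4-hydroxy-3,4a-dimethyl-3-[(2R,5E,9E)-2-methyl-10-phenyldeca-5,9-dien-1-yl]tetrahydro-3H-furo[3,2-c][1,2]dioxin-6(4H)-one
Product: 23 O-[(3R,4S,4aS,7aS)-3,4a-dimethyl-3-[(2R,5E,9E)-2-methyl-10-phenyldeca-5,9-dien-1-yl]-6-oxohexahydro-3H-furo[3,2-c][1,2]dioxin-4-yl] O-phenyl carbonothioate
Conditions: PhOC(S)Cl, DMAP, MeCN, rt
Reagents that add atoms: O-phenyl carbonochloridothioate, S=C(Cl)Oc1ccccc1
Why: Thioacylation of the secondary alcohol gives a Barton–McCombie precursor under a base mild enough not to trigger retro-oxa-Michael opening of the peroxide ring.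

Step 18
Reactants: 23 O-[(3R,4S,4aS,7aS)-3,4a-dimethyl-3-[(2R,5E,9E)-2-methyl-10-phenyldeca-5,9-dien-1-yl]-6-oxohexahydro-3H-furo[3,2-c][1,2]dioxin-4-yl] O-phenyl carbonothioate
Product: 24 (3R,4aS,7aS)-3,4a-dimethyl-3-[(2R,5E,9E)-2-methyl-10-phenyldeca-5,9-dien-1-yl]tetrahydro-3H-furo[3,2-c][1,2]dioxin-6(4H)-one (CNP0365311.2)
Conditions: Bu3SnH, Et3B (cat.), air, toluene, rt
Reagents that add atoms: none
Why: Barton–McCombie deoxygenation at room temperature; the ring radical at C4 should be reduced by the stannane faster than it attacks the O–O bond, for which the ring geometry is poorly suited, and no stereocentre remains at C4.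

**Compound list**

1 | pent-4-en-1-ol | OCCCC=C | starting material
2 | styrene | C=Cc1ccccc1 | starting material
3 | (4E)-5-phenylpent-4-en-1-ol | OCCC/C=C/c1ccccc1 | intermediate
4 | 1-phenyl-1H-tetrazole-5-thiol | Sc1nnnn1-c1ccccc1 | starting material
5 | 1-phenyl-5-{[(4E)-5-phenylpent-4-en-1-yl]sulfanyl}-1H-tetrazole | S(CCC/C=C/c1ccccc1)c1nnnn1-c1ccccc1 | intermediate
6 | 1-phenyl-5-{[(4E)-5-phenylpent-4-en-1-yl]sulfonyl}-1H-tetrazole | O=S(=O)(CCC/C=C/c1ccccc1)c1nnnn1-c1ccccc1 | intermediate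
7 | (R)-citronellal, (3R)-3,7-dimethyloct-6-enal | C[C@H](CCC=C(C)C)CC=O | starting material
8 | (4R)-4,8-dimethylnon-7-en-1-yne | C[C@H](CCC=C(C)C)CC#C | intermediate
9 | (4R)-4-methylhept-6-ynal | C[C@H](CCC=O)CC#C | intermediate
10 | (4R,7E,11E)-4-methyl-12-phenyldodeca-7,11-dien-1-yne | C[C@H](CC/C=C/CC/C=C/c1ccccc1)CC#C | intermediate
11 | dimethyl[(1E,4R,7E,11E)-2,4-dimethyl-12-phenyldodeca-1,7,11-trien-1-yl]alumane | C[Al](C)/C=C(\C)C[C@H](C)CC/C=C/CC/C=C/c1ccccc1 | intermediate
12 | (2E,5R,8E,12E)-3,5-dimethyl-13-phenyltrideca-2,8,12-trien-1-ol | OC/C=C(\C)C[C@H](C)CC/C=C/CC/C=C/c1ccccc1 | intermediate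
13 | [(2S,3S)-3-methyl-3-[(2R,5E,9E)-2-methyl-10-phenyldeca-5,9-dien-1-yl]oxiran-2-yl]methanol | OC[C@@H]1O[C@@]1(C)C[C@H](C)CC/C=C/CC/C=C/c1ccccc1 | intermediate
14 | (2R,3S)-3-methyl-3-[(2R,5E,9E)-2-methyl-10-phenyldeca-5,9-dien-1-yl]oxirane-2-carbaldehyde | O=C[C@@H]1O[C@@]1(C)C[C@H](C)CC/C=C/CC/C=C/c1ccccc1 | intermediate
15 | (1RS)-1-[(2S,3S)-3-methyl-3-[(2R,5E,9E)-2-methyl-10-phenyldeca-5,9-dien-1-yl]oxiran-2-yl]prop-2-yn-1-ol (both carbinol epimers) | C#CC(O)[C@@H]1O[C@@]1(C)C[C@H](C)CC/C=C/CC/C=C/c1ccccc1 | intermediate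
16 | 1-[(2R,3S)-3-methyl-3-[(2R,5E,9E)-2-methyl-10-phenyldeca-5,9-dien-1-yl]oxiran-2-yl]prop-2-yn-1-one | C#CC(=O)[C@@H]1O[C@@]1(C)C[C@H](C)CC/C=C/CC/C=C/c1ccccc1 | intermediate
17 | (2S)-2-[(2S,3S)-3-methyl-3-[(2R,5E,9E)-2-methyl-10-phenyldeca-5,9-dien-1-yl]oxiran-2-yl]but-3-yn-2-ol | C#C[C@](C)(O)[C@@H]1O[C@@]1(C)C[C@H](C)CC/C=C/CC/C=C/c1ccccc1 | intermediate
18 | (2S)-2-[(2R,3S)-3-methyl-3-[(2R,5E,9E)-2-methyl-10-phenyldeca-5,9-dien-1-yl]oxiran-2-yl]but-3-yn-2-yl trifluoroacetate | C#C[C@](C)(OC(=O)C(F)(F)F)[C@@H]1O[C@@]1(C)C[C@H](C)CC/C=C/CC/C=C/c1ccccc1 | intermediate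
19 | (Sa)-4-[(2S,3S)-3-methyl-3-[(2R,5E,9E)-2-methyl-10-phenyldeca-5,9-dien-1-yl]oxiran-2-yl]penta-2,3-dienoic acid (allene axis Sa) | OC(=O)[CH]=[C@@]=C(C)[C@@H]1O[C@@]1(C)C[C@H](C)CC/C=C/CC/C=C/c1ccccc1 | intermediate
20 | (5R)-5-methyl-5-[(2R,3S)-3-methyl-3-[(2R,5E,9E)-2-methyl-10-phenyldeca-5,9-dien-1-yl]oxiran-2-yl]furan-2(5H)-one | C[C@]1(OC(=O)C=C1)[C@@H]2O[C@@]2(C)C[C@H](C)CC/C=C/CC/C=C/c3ccccc3 | intermediate
21 | (5R)-5-[(1S,2R,4R,7E,11E)-2-hydroperoxy-1-hydroxy-2,4-dimethyl-12-phenyldodeca-7,11-dien-1-yl]-5-methylfuran-2(5H)-one | C[C@]1(OC(=O)C=C1)[C@H](O)[C@](C)(OO)C[C@H](C)CC/C=C/CC/C=C/c2ccccc2 | intermediate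
22 | (3R,4S,4aS,7aS)-4-hydroxy-3,4a-dimethyl-3-[(2R,5E,9E)-2-methyl-10-phenyldeca-5,9-dien-1-yl]tetrahydro-3H-furo[3,2-c][1,2]dioxin-6(4H)-one (cis-fused 1,2-dioxane/γ-lactone) | C[C@H](CC/C=C/CC/C=C/c1ccccc1)C[C@]1(C)[C@@H](O)[C@]2(C)OC(=O)C[C@@H]2OO1 | intermediate
23 | O-[(3R,4S,4aS,7aS)-3,4a-dimethyl-3-[(2R,5E,9E)-2-methyl-10-phenyldeca-5,9-dien-1-yl]-6-oxohexahydro-3H-furo[3,2-c][1,2]dioxin-4-yl] O-phenyl carbonothioate | C[C@H](CC/C=C/CC/C=C/c1ccccc1)C[C@]1(C)[C@@H](OC(=S)Oc3ccccc3)[C@]2(C)OC(=O)C[C@@H]2OO1 | intermediate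
24 | (3R,4aS,7aS)-3,4a-dimethyl-3-[(2R,5E,9E)-2-methyl-10-phenyldeca-5,9-dien-1-yl]tetrahydro-3H-furo[3,2-c][1,2]dioxin-6(4H)-one (CNP0365311.2) | C[C@H](CC/C=C/CC/C=C/c1ccccc1)C[C@]1(C)C[C@]2(C)OC(=O)C[C@@H]2OO1 | target

**Step count**

Total step count: 18. Longest linear sequence: 16 steps (steps 1 to 3 and then 6 to 18, from pent-4-en-1-ol 1 and styrene 2). The branch from (R)-citronellal 7 (steps 4 and 5) joins at step 6 and runs 15 steps to the target.

**Steps most likely to fail**

Step 14. Once allenoic acid 19 accumulates, zerovalent palladium may insert into the allylic C–O bond of its epoxide, and the allenylpalladium may lose its axial configuration before CO insertion; acid set free in the carbonylation could also open the epoxide. The fallback sets out from trifluoroacetate 18 and avoids palladium. Anti SN2′ substitution with LiCuBr2 (THF, −60 °C) should give the bromoallene (2S,3S)-2-[(Sa)-4-bromobuta-2,3-dien-2-yl]-3-methyl-3-[(2R,5E,9E)-2-methyl-10-phenyldeca-5,9-dien-1-yl]oxirane F1. Bromine–lithium exchange (t-BuLi, Et2O, −90 °C) and quenching with CO2 should give allenoic acid 19 with retention, this time isolated. AgNO3 in acetone then closes it to butenolide 20, where the route is rejoined.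

Step 17. The C4 hydroxyl sits between two quaternary carbons, so thioacylation may be too slow, and forcing it with base or heat invites retro-oxa-Michael opening of the peroxide ring. The fallback sets out from epoxy butenolide 20, never creates the C4 hydroxyl, and replaces steps 15 to 18. Stereospecific deoxygenation of the epoxide (CH3ReO3 cat., PPh3) should give the alkene (5R)-5-[(1E,4R,7E,11E)-2,4-dimethyl-12-phenyldodeca-1,7,11-trien-1-yl]-5-methylfuran-2(5H)-one F2. Bromohydroperoxidation (1,3-dibromo-5,5-dimethylhydantoin, anhydrous H2O2, Et2O, −40 °C; anti addition, hydroperoxide at the tertiary carbon) should give (5R)-5-[(1S,2R,4R,7E,11E)-1-bromo-2-hydroperoxy-2,4-dimethyl-12-phenyldodeca-7,11-dien-1-yl]-5-methylfuran-2(5H)-one F3. Et2NH in CF3CH2OH should close it to the bromide (3R,4S,4aR,7aS)-4-bromo-3,4a-dimethyl-3-[(2R,5E,9E)-2-methyl-10-phenyldeca-5,9-dien-1-yl]tetrahydro-3H-furo[3,2-c][1,2]dioxin-6(4H)-one F4, and Bu3SnH/Et3B then removes the bromine and gives target 24. In this detour the face of bromonium formation is under substrate control only, and the side-chain alkenes compete for the bromonium source, so the C3 epimers might have to be separated at the stage of the bromide.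

Step 12. Chelation may compete with non-chelated (Felkin–Anh) addition and erode the facial selectivity, and the Grignard reagent may deprotonate the terminal ynone or add to it in a conjugate sense. The fallback sets out from aldehyde 14 and exchanges the roles of the two carbon groups. MeMgBr should give (1RS)-1-[(2S,3S)-3-methyl-3-[(2R,5E,9E)-2-methyl-10-phenyldeca-5,9-dien-1-yl]oxiran-2-yl]ethan-1-ol F5, and Dess–Martin oxidation should give the methyl ketone 1-[(2R,3S)-3-methyl-3-[(2R,5E,9E)-2-methyl-10-phenyldeca-5,9-dien-1-yl]oxiran-2-yl]ethan-1-one F6. Lithium (trimethylsilyl)acetylide under non-chelating conditions (THF/HMPA, −78 °C) should add under Felkin–Anh control, with the epoxide C–O bond anti to the nucleophile. This is the face opposite to the chelate face, so with methyl and alkynyl exchanged the same carbinol configuration results, in (2S)-2-[(2S,3S)-3-methyl-3-[(2R,5E,9E)-2-methyl-10-phenyldeca-5,9-dien-1-yl]oxiran-2-yl]-4-(trimethylsilyl)but-3-yn-2-ol F7. K2CO3 in MeOH then removes the silyl group and gives alcohol 17, where the route is rejoined.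

Further compounds
F1 | step 14 | (2S,3S)-2-[(Sa)-4-bromobuta-2,3-dien-2-yl]-3-methyl-3-[(2R,5E,9E)-2-methyl-10-phenyldeca-5,9-dien-1-yl]oxirane | Br[CH]=[C@@]=C(C)[C@@H]1O[C@@]1(C)C[C@H](C)CC/C=C/CC/C=C/c1ccccc1
F2 | step 17 | (5R)-5-[(1E,4R,7E,11E)-2,4-dimethyl-12-phenyldodeca-1,7,11-trien-1-yl]-5-methylfuran-2(5H)-one | C[C@]1(OC(=O)C=C1)/C=C(\C)C[C@H](C)CC/C=C/CC/C=C/c2ccccc2
F3 | step 17 | (5R)-5-[(1S,2R,4R,7E,11E)-1-bromo-2-hydroperoxy-2,4-dimethyl-12-phenyldodeca-7,11-dien-1-yl]-5-methylfuran-2(5H)-one | C[C@]1(OC(=O)C=C1)[C@H](Br)[C@](C)(OO)C[C@H](C)CC/C=C/CC/C=C/c2ccccc2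
F4 | step 17 | (3R,4S,4aR,7aS)-4-bromo-3,4a-dimethyl-3-[(2R,5E,9E)-2-methyl-10-phenyldeca-5,9-dien-1-yl]tetrahydro-3H-furo[3,2-c][1,2]dioxin-6(4H)-one | C[C@H](CC/C=C/CC/C=C/c1ccccc1)C[C@]1(C)[C@@H](Br)[C@]2(C)OC(=O)C[C@@H]2OO1
F5 | step 12 | (1RS)-1-[(2S,3S)-3-methyl-3-[(2R,5E,9E)-2-methyl-10-phenyldeca-5,9-dien-1-yl]oxiran-2-yl]ethan-1-ol | CC(O)[C@@H]1O[C@@]1(C)C[C@H](C)CC/C=C/CC/C=C/c1ccccc1
F6 | step 12 | 1-[(2R,3S)-3-methyl-3-[(2R,5E,9E)-2-methyl-10-phenyldeca-5,9-dien-1-yl]oxiran-2-yl]ethan-1-one | CC(=O)[C@@H]1O[C@@]1(C)C[C@H](C)CC/C=C/CC/C=C/c1ccccc1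
F7 | step 12 | (2S)-2-[(2S,3S)-3-methyl-3-[(2R,5E,9E)-2-methyl-10-phenyldeca-5,9-dien-1-yl]oxiran-2-yl]-4-(trimethylsilyl)but-3-yn-2-ol | C[Si](C)(C)C#C[C@](C)(O)[C@@H]1O[C@@]1(C)C[C@H](C)CC/C=C/CC/C=C/c1ccccc1
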